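**Plan**
1. Numbering: ring A has C1 CH2O-acyl, C2 O-aryl, C3 OH, C5 OCH3; ring B has C1' O-aryl, C3' OH, C5' CH3. The cuts are, in order, the benzylic CH2–O bond to palmitate, the three ring B bonds C2'–C3', C1'–C6' and C3'–C4', and finally O–C1' (ring A phenoxide plus a two-carbon unit from trichloroethylene).
2. Enabling feature: ring B is a 1',3',5'-trisubstituted resorcinol monoether with hydrogen at C2', C4' and C6'. C1'–C2' therefore map onto an aryl ethynyl ether, and C3'–C4'–C5'(CH3)–C6' map onto the four ring carbons of 3-methylcyclobutenone.
3. Forward: ring A is bought as 2-hydroxy-5-methoxybenzaldehyde. Its C3 oxygen enters by bromination and copper-catalysed hydroxylation, C3–OH is masked as a MOM ether, CHO is reduced and silylated, and the C2 phenol becomes the ethynyl ether.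
4. Ring B is the only ring made. It grows on that ethynyl ether by thermal benzannulation with 3-methylcyclobutenone (from propyne and dichloroketene), so no Ullmann- or Chan–Lam-type C–O coupling at the hindered C2 oxygen is needed.
5. The chain is joined last: desilylation, Mitsunobu esterification of the alcohol alone with palmitic acid, then mild MOM removal.
6. The target has no stereocentre and no stereogenic double bond. Only regiochemistry needs control, and it comes from phenol-directed bromination, dianion alkylation and the polarity of the ynol ether.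

Key step: step 10

Remark: ethynyl ether 14 (sensitive to acid and heat) and cyclobutenone 19 (volatile) are assumed to be made shortly before step 10 and handled as solutions.

**Step 1**
Reactants: 1 2-hydroxy-5-methoxybenzaldehyde
Product: 2 3-bromo-2-hydroxy-5-methoxybenzaldehyde
Conditions: Br2 (1.05 equiv), NaOAc, AcOH, rt
Reagents that add atoms: bromine, BrBr
Why: Electrophilic aromatic bromination, in which the free phenol is the strongest director and its para position carries OCH3, so bromine should enter C3 ortho to OH while NaOAc buffers the HBr.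

**Step 2**
Reactants: 2 3-bromo-2-hydroxy-5-methoxybenzaldehyde
Product: 3 2,3-dihydroxy-5-methoxybenzaldehyde
Conditions: NaOH (aq), Cu powder (cat.), N2, reflux; then HCl (aq), 0 °C
Reagents that add atoms: sodium hydroxide, [Na+].[OH-]
Why: Ullmann-type copper-catalysed hydroxylation of an ortho-bromophenoxide, the reaction type that converts 5-bromovanillin into 5-hydroxyvanillin; the phenoxide deactivates the aldehyde toward Cannizzaro reaction and exclusion of air protects the catecholate.

**Step 3**
Reactants: 3 2,3-dihydroxy-5-methoxybenzaldehyde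
Product: 5 2-hydroxy-5-methoxy-3-(methoxymethoxy)benzaldehyde, via disodium catecholate 4 (not isolated)
Conditions: NaH (2.1 equiv), DMF, 0 °C; MOMCl (1.0 equiv), 0 °C → rt; then aq NH4Cl
Reagents that add atoms: chloromethyl methyl ether (MOMCl), COCCl
Why: Regioselective Williamson-type mono-O-alkylation of a catechol dianion, in which the C2 oxide is delocalised into the ortho formyl group and the more basic C3 oxide should take the single equivalent of MOMCl.

**Step 4**
Reactants: 5 2-hydroxy-5-methoxy-3-(methoxymethoxy)benzaldehyde
Product: 6 2-(hydroxymethyl)-4-methoxy-6-(methoxymethoxy)phenol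
Conditions: NaBH4, MeOH, 0 °C
Reagents that add atoms: none
Why: Borohydride reduction of an aryl aldehyde, to which the acetal and the aryl ethers are inert; the product is kept cold and silylated directly.

**Step 5**
Reactants: 6 2-(hydroxymethyl)-4-methoxy-6-(methoxymethoxy)phenol
Product: 7 4-methoxy-2-(methoxymethoxy)-6-[(triisopropylsilyloxy)methyl]phenol
Conditions: TIPSCl (1.05 equiv), imidazole, CH2Cl2, 0 °C → rt
Reagents that add atoms: triisopropylsilyl chloride (TIPSCl), CC(C)[Si](Cl)(C(C)C)C(C)C
Why: Chemoselective silylation with silyl chloride and imidazole, in which the bulky reagent should reach the primary benzylic alcohol far faster than a phenol flanked by two ortho substituents, as is known for salicyl alcohols.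

**Step 6**
Reactants: 7 4-methoxy-2-(methoxymethoxy)-6-[(triisopropylsilyloxy)methyl]phenol; 8 trichloroethylene
Product: 11 (E)-1,2-dichlorovinyl 4-methoxy-2-(methoxymethoxy)-6-[(triisopropylsilyloxy)methyl]phenyl ether, via potassium phenoxide 9 (not isolated), via dichloroacetylene 10 (not isolated)
Conditions: KH (1.2 equiv), THF, 0 °C; 8 (1.1 equiv), −50 °C → rt
Reagents that add atoms: none
Why: First half of the trichloroethylene route to ynol ethers (elimination then addition), in which base removes HCl from 8, the aryloxide adds anti to the slim linear dichloroacetylene to set the E geometry, and silyl migration is disfavoured because the phenoxide is the more stable anion.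

**Step 7**
Reactants: 11 (E)-1,2-dichlorovinyl aryl ether
Product: 14 ethynyl 4-methoxy-2-(methoxymethoxy)-6-[(triisopropylsilyloxy)methyl]phenyl ether, via chloroethynyl ether 12 (not isolated), via lithium acetylide 13 (not isolated)
Conditions: n-BuLi (2.3 equiv), THF, −78 → −40 °C; MeOH, −78 °C; neutral work-up, Et3N-deactivated silica
Reagents that add atoms: none
Why: Second half of the same route (β-elimination of HCl, then chlorine–lithium exchange and protonation); any stray ring lithiation at C4 between OMOM and OCH3 is undone by the same proton quench.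

**Step 8**
Reactants: 15 propyne; 16 trichloroacetyl chloride
Product: 18 4,4-dichloro-3-methylcyclobut-2-en-1-one, via dichloroketene 17 (not isolated)
Conditions: Zn–Cu couple, Et2O/DME, excess 15 condensed in, 0 °C → rt, dry-ice condenser
Reagents that add atoms: none
Why: Ketene–alkyne (2+2) cycloaddition with dichloroketene made by zinc dechlorination, in which the ketene carbonyl carbon bonds to the terminal alkyne carbon so that the methyl group ends up at C3, as established for 1-hexyne.

**Step 9**
Reactants: 18 4,4-dichloro-3-methylcyclobut-2-en-1-one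
Product: 19 3-methylcyclobut-2-en-1-one
Conditions: Zn dust, AcOH, TMEDA, EtOH, 0 °C → rt; extraction into pentane, careful distillation
Reagents that add atoms: none
Why: Zinc-mediated reductive dechlorination of an α,α-dichloroketone, with the AcOH/TMEDA buffer known to suppress chloride migration and over-reduction in 3-alkylcyclobutenone preparations.

**Step 10**
Reactants: 14 ethynyl 4-methoxy-2-(methoxymethoxy)-6-[(triisopropylsilyloxy)methyl]phenyl ether; 19 3-methylcyclobut-2-en-1-one
Product: 24 3-{4-methoxy-2-(methoxymethoxy)-6-[(triisopropylsilyloxy)methyl]phenoxy}-5-methylphenol, via vinylketene 20 (not isolated), via isopropenylcyclobutenone 21 (not isolated), via dienylketene 22 (not isolated), via cyclohexadienone 23 (not isolated)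
Conditions: 19 (1.3 equiv), toluene (0.4 M), sealed tube, 80 °C then 120 °C; crude product stirred with KOH, MeOH, rt
Reagents that add atoms: none
Why: Heating opens 19 by a 4π electrocyclic reaction to vinylketene 20, and ynol ether 14 adds to it in a (2+2) cycloaddition in which the hydrogen-bearing, nucleophilic alkyne carbon (C2') bonds to the ketene carbonyl carbon (C3') and the oxygen-bearing alkyne carbon (C1') bonds to the ketene α-carbon (C6'), giving racemic 21. At the higher temperature 21 opens reversibly (4π) to dienylketene 22, whose isomer with ketene and isopropenyl groups cis on the central double bond closes by 6π electrocyclisation between C3' and C4' to cyclohexadienone 23, and irreversible tautomerisation to phenol 24 drains the equilibria. The closest known reaction type is the Danheiser benzannulation of 3-alkylcyclobutenones with alkoxy-, siloxy- and aryloxyalkynes, which delivers resorcinol monoethers. Ring B, the only ring closed, forms in a pericyclic six-electron mode that turns an open trienone chain into a six-membered carbocycle, and no stereocentre remains because the single one of 21 is erased on ring opening. The step needs one orientation of the (2+2) addition, and the oxygen lone pair of 14 secures it by making the terminal alkyne carbon the nucleophilic end, so that OH, aryloxy and CH3 end up mutually meta and the two ring B oxygens are differentiated from the outset. An aryl ynol ether has no β-hydrogen for retro-ene loss, its two ortho substituents should slow polymerisation, and the KOH/MeOH treatment only returns any phenol that excess 20 has acylated.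

**Step 11**
Reactants: 24 3-{4-methoxy-2-(methoxymethoxy)-6-[(triisopropylsilyloxy)methyl]phenoxy}-5-methylphenol
Product: 25 3-[2-(hydroxymethyl)-4-methoxy-6-(methoxymethoxy)phenoxy]-5-methylphenol
Conditions: Bu4NF, AcOH (1:1), THF, rt
Reagents that add atoms: none
Why: Fluoride desilylation driven by Si–F bond formation, with AcOH keeping the phenol protonated and with the MOM acetal and diaryl ether untouched.

**Step 12**
Reactants: 25 3-[2-(hydroxymethyl)-4-methoxy-6-(methoxymethoxy)phenoxy]-5-methylphenol; 26 palmitic acid
Product: 28 2-(3-hydroxy-5-methylphenoxy)-5-methoxy-3-(methoxymethoxy)benzyl palmitate, via alkoxyphosphonium palmitate 27 (not isolated)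
Conditions: 26 (1.1 equiv), PPh3, DIAD, THF, 0 °C → rt
Reagents that add atoms: none
Why: Mitsunobu esterification, in which only the alcohol is activated as an oxyphosphonium ion and the carboxylate (acid pKa about 5) outcompetes the phenol (pKa about 10) as nucleophile, a chemoselectivity known for phenolic benzyl alcohols such as vanillyl alcohol.

**Step 13**
Reactants: 28 2-(3-hydroxy-5-methylphenoxy)-5-methoxy-3-(methoxymethoxy)benzyl palmitate
Product: 29 betaethrin H, 3-hydroxy-2-(3-hydroxy-5-methylphenoxy)-5-methoxybenzyl palmitate
Conditions: NaHSO4·SiO2, CH2Cl2, rt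
Reagents that add atoms: none
Why: Acid-catalysed hydrolysis of a phenolic MOM acetal on a mild heterogeneous acid that tolerates esters; the benzylic C–O bond should stay intact because both the C3 and C5 oxygens are meta to the benzylic carbon and cannot stabilise a cation there.

**Compound list**
1 | 2-hydroxy-5-methoxybenzaldehyde | COc1ccc(O)c(C=O)c1 | starting material
2 | 3-bromo-2-hydroxy-5-methoxybenzaldehyde | COc1cc(Br)c(O)c(C=O)c1 | intermediate
3 | 2,3-dihydroxy-5-methoxybenzaldehyde | COc1cc(O)c(O)c(C=O)c1 | intermediate
4 | disodium 3-formyl-5-methoxybenzene-1,2-diolate | COc1cc([O-])c([O-])c(C=O)c1.[Na+].[Na+] | intermediate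
5 | 2-hydroxy-5-methoxy-3-(methoxymethoxy)benzaldehyde | COCOc1cc(OC)cc(C=O)c1O | intermediate
6 | 2-(hydroxymethyl)-4-methoxy-6-(methoxymethoxy)phenol | COCOc1cc(OC)cc(CO)c1O | intermediate
7 | 4-methoxy-2-(methoxymethoxy)-6-[(triisopropylsilyloxy)methyl]phenol | COCOc1cc(OC)cc(CO[Si](C(C)C)(C(C)C)C(C)C)c1O | intermediate
8 | trichloroethylene | ClC=C(Cl)Cl | starting material
9 | potassium 4-methoxy-2-(methoxymethoxy)-6-[(triisopropylsilyloxy)methyl]phenoxide | COCOc1cc(OC)cc(CO[Si](C(C)C)(C(C)C)C(C)C)c1[O-].[K+] | intermediate
10 | dichloroacetylene | ClC#CCl | intermediate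
11 | (E)-1,2-dichlorovinyl 4-methoxy-2-(methoxymethoxy)-6-[(triisopropylsilyloxy)methyl]phenyl ether | COCOc1cc(OC)cc(CO[Si](C(C)C)(C(C)C)C(C)C)c1O/C(Cl)=C\Cl | intermediate
12 | chloroethynyl 4-methoxy-2-(methoxymethoxy)-6-[(triisopropylsilyloxy)methyl]phenyl ether | COCOc1cc(OC)cc(CO[Si](C(C)C)(C(C)C)C(C)C)c1OC#CCl | intermediate
13 | lithium acetylide of 14 (lithioethynyl aryl ether) | COCOc1cc(OC)cc(CO[Si](C(C)C)(C(C)C)C(C)C)c1OC#C[Li] | intermediate
14 | ethynyl 4-methoxy-2-(methoxymethoxy)-6-[(triisopropylsilyloxy)methyl]phenyl ether | C#COc1c(CO[Si](C(C)C)(C(C)C)C(C)C)cc(OC)cc1OCOC | intermediate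
15 | propyne | CC#C | starting material
16 | trichloroacetyl chloride | ClC(Cl)(Cl)C(Cl)=O | starting material
17 | dichloroketene | ClC(Cl)=C=O | intermediate
18 | 4,4-dichloro-3-methylcyclobut-2-en-1-one | CC1=CC(=O)C1(Cl)Cl | intermediate
19 | 3-methylcyclobut-2-en-1-one | CC1=CC(=O)C1 | intermediate
20 | 3-methylbuta-1,3-dien-1-one (isopropenylketene) | CC(=C)C=C=O | intermediate
21 | racemic 3-aryloxy-4-(prop-1-en-2-yl)cyclobut-2-en-1-one (aryl = ring A unit of 14) | CC(=C)C1C(=O)C=C1Oc2c(CO[Si](C(C)C)(C(C)C)C(C)C)cc(OC)cc2OCOC | intermediate
22 | (3E)-3-aryloxy-5-methylhexa-1,3,5-trien-1-one (ketene and isopropenyl cis) | O=C=C/C(Oc1c(CO[Si](C(C)C)(C(C)C)C(C)C)cc(OC)cc1OCOC)=C\C(C)=C | intermediate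
23 | 3-aryloxy-5-methylcyclohexa-2,4-dien-1-one | CC1=CC(Oc2c(CO[Si](C(C)C)(C(C)C)C(C)C)cc(OC)cc2OCOC)=CC(=O)C1 | intermediate
24 | 3-{4-methoxy-2-(methoxymethoxy)-6-[(triisopropylsilyloxy)methyl]phenoxy}-5-methylphenol | COc1cc(CO[Si](C(C)C)(C(C)C)C(C)C)c(Oc2cc(C)cc(O)c2)c(OCOC)c1 | intermediate
25 | 3-[2-(hydroxymethyl)-4-methoxy-6-(methoxymethoxy)phenoxy]-5-methylphenol | COc1cc(CO)c(Oc2cc(C)cc(O)c2)c(OCOC)c1 | intermediate
26 | palmitic acid | CCCCCCCCCCCCCCCC(=O)O | starting material
27 | benzyloxy(triphenyl)phosphonium palmitate derived from 25 | COc1cc(CO[P+](c2ccccc2)(c2ccccc2)c2ccccc2)c(Oc2cc(C)cc(O)c2)c(OCOC)c1.CCCCCCCCCCCCCCCC(=O)[O-] | intermediate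
28 | 2-(3-hydroxy-5-methylphenoxy)-5-methoxy-3-(methoxymethoxy)benzyl palmitate | CCCCCCCCCCCCCCCC(=O)OCc1cc(OC)cc(OCOC)c1Oc1cc(C)cc(O)c1 | intermediate
29 | betaethrin H | CCCCCCCCCCCCCCCC(=O)OCc1cc(OC)cc(O)c1Oc1cc(C)cc(O)c1 | target

**Step count**
Total steps: 13.
Longest linear sequence: 11 (steps 1–7 and 10–13); steps 8 and 9 form the short branch.

**Steps most likely to fail**

1. Step 10.
 - Risk: thermal oligomerisation of the terminal ynol ether and dimerisation of the vinylketene may outrun the (2+2) capture, because an aryloxy group polarises the alkyne less strongly than an alkoxy group.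
 - Fallback, from 14 back to 24: the same vinylketene 20 is released at room temperature by photochemical Wolff rearrangement, the second-generation diazoketone variant of the benzannulation. Commercial 3-methylbut-3-en-2-one is trifluoroacetylated (LiN(SiMe3)2, CF3CO2CH2CF3, THF, −78 °C) to 1,1,1-trifluoro-5-methylhex-5-ene-2,4-dione F1. Detrifluoroacetylative diazo transfer (MsN3, Et3N, H2O, MeCN, rt) gives 1-diazo-3-methylbut-3-en-2-one F2. Irradiation of F2 together with 14 (300 nm, CH2Cl2, rt) should consume the sensitive alkyne as 21 without heat. Only then is the solution warmed (toluene, 80–110 °C) to carry 21 through 22 and 23 to 24. The same three ring B bonds are formed.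

2. Step 2.
 - Risk: air oxidation of the electron-rich catecholate in hot alkali, incomplete displacement of bromide, or reductive loss of bromine.
 - Fallback, from 2 back to 3: the oxygen is first installed as a robust methyl ether by copper-catalysed methoxylation (NaOMe, CuBr cat., MeOH/DMF, 100 °C, the reaction type that gives syringaldehyde from 5-bromovanillin) to give 2-hydroxy-3,5-dimethoxybenzaldehyde F3. Chelation-directed demethylation (AlCl3, pyridine, CH2Cl2, reflux; then aq HCl) then cleaves only the methoxy group next to the free phenol. The catechol 3 appears only on acidic work-up and the C5 methoxy group, which has no neighbouring phenoxide, is retained.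

3. Step 13.
 - Risk: acid-induced ionisation of the benzylic C–O bond followed by Friedel–Crafts closure onto the nucleophilic ring B, ester cleavage, or sluggish acetal hydrolysis.
 - Fallback, from 24 back to 29: the order of events is changed so that no acid ever meets the ester. The MOM group of 24 is removed while the benzylic oxygen is still silylated (NaHSO4·SiO2, CH2Cl2, or dilute HCl in THF/i-PrOH) to give 2-(3-hydroxy-5-methylphenoxy)-5-methoxy-3-[(triisopropylsilyloxy)methyl]phenol F4. Bu4NF/AcOH in THF gives 3-(hydroxymethyl)-2-(3-hydroxy-5-methylphenoxy)-5-methoxyphenol F5. The neutral Mitsunobu esterification with 26 (PPh3, DIAD, THF, 0 °C), running through the alkoxyphosphonium palmitate of the triol F6, becomes the last step and acylates only the alcohol to give 29.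

**Further compounds**
F1 | step 10 | 1,1,1-trifluoro-5-methylhex-5-ene-2,4-dione | CC(=C)C(=O)CC(=O)C(F)(F)F
F2 | step 10 | 1-diazo-3-methylbut-3-en-2-one | CC(=C)C(=O)C=[N+]=[N-]
F3 | step 2 | 2-hydroxy-3,5-dimethoxybenzaldehyde | COc1cc(OC)c(O)c(C=O)c1
F4 | step 13 | 2-(3-hydroxy-5-methylphenoxy)-5-methoxy-3-[(triisopropylsilyloxy)methyl]phenol | COc1cc(O)c(Oc2cc(C)cc(O)c2)c(CO[Si](C(C)C)(C(C)C)C(C)C)c1
F5 | step 13 | 3-(hydroxymethyl)-2-(3-hydroxy-5-methylphenoxy)-5-methoxyphenol | COc1cc(O)c(Oc2cc(C)cc(O)c2)c(CO)c1
F6 | step 13 | benzyloxy(triphenyl)phosphonium palmitate derived from F5 | COc1cc(O)c(Oc2cc(C)cc(O)c2)c(CO[P+](c2ccccc2)(c2ccccc2)c2ccccc2)c1.CCCCCCCCCCCCCCCC(=O)[O-]
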